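The route rests on opening the O1–C2 bond of the 2,3-dihydrobenzofuran. C2 is a benzylic carbon of ring D and is para-related to that ring's oxygen substituent, so a C2 carbinol ionises easily, and the phenol oxygen on ring C can reach C2 through a five-membered ring. One acid treatment therefore closes the furan ring and fixes C2 trans to the already set C3, whichever carbinol epimer is used. The precursor is a 1-aryl-2-(5-allyl-2-hydroxy-3-methoxyphenyl)propane-1,3-diol from an auxiliary-controlled aldol, carried with its primary hydroxyl silylated. The allyl group later becomes the lactone by cross-metathesis, Ireland–Claisen rearrangement with the ring B acid, and ozonolysis.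

Key step: step 10

Ring letters: A = guaiacyl ring on the glycerol unit, B = aryl ether ring on the lactone alpha-benzyl group, C = benzo ring of the dihydrobenzofuran, D = its 2-aryl ring.
Assumption: aldehyde 1, the ortho-formylation product of eugenol, is bought as such.

Step 1
Reactants: 1 5-allyl-2-hydroxy-3-methoxybenzaldehyde
Product: 2 5-allyl-2-(allyloxy)-3-methoxybenzaldehyde
Conditions: allyl bromide, K2CO3, DMF, rt
Reagents that add atoms: allyl bromide, C=CCBr
Why: Williamson O-alkylation of the phenoxide; the allyl ether masks the ring C phenol through the enolate and hydride steps and is later removable under neutral conditions that leave the C-allyl group and silyl ethers alone.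

Step 2
Reactants: 2 5-allyl-2-(allyloxy)-3-methoxybenzaldehyde
Product: 3 1-(allyloxy)-2-methoxy-6-(2-methoxyethenyl)-4-allylbenzene (E/Z mixture)
Conditions: MeOCH2PPh3Cl, KOtBu, THF, 0 °C → rt
Reagents that add atoms: (methoxymethyl)triphenylphosphonium chloride, COC[P+](c1ccccc1)(c1ccccc1)c1ccccc1.[Cl-]
Why: Wittig methoxymethylenation of the aryl aldehyde adds the one carbon needed for the arylacetic acid; the enol ether geometry is of no consequence.

Step 3
Reactants: 3 enol ether
Product: 5 2-[5-allyl-2-(allyloxy)-3-methoxyphenyl]acetic acid, via arylacetaldehyde 4 (not isolated)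
Conditions: 2 M HCl, THF, 45 °C; then NaClO2, NaH2PO4, 2-methyl-2-butene, t-BuOH/H2O, 0 °C → rt
Reagents that add atoms: water, O; sodium chlorite, [Na+].[O-]Cl=O
Why: Acid hydrolysis of the enol ether followed directly by Pinnick oxidation, with 2-methyl-2-butene scavenging hypochlorous acid so that the two allyl groups and the arene are spared and the self-condensing arylacetaldehyde is never stored.

Step 4
Reactants: 5 arylacetic acid; 6 (S)-4-benzyl-2-oxazolidinone
Product: 8 (S)-3-{2-[5-allyl-2-(allyloxy)-3-methoxyphenyl]acetyl}-4-benzyloxazolidin-2-one, via mixed pivalic anhydride 7 (not isolated)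
Conditions: PivCl, Et3N, THF, −20 °C; then 6, LiCl, −20 °C → rt
Reagents that add atoms: none
Why: N-Acylation of the oxazolidinone through the mixed pivalic anhydride under LiCl/Et3N activation, a standard imide synthesis that needs no strong base.

Step 5
Reactants: 9 vanillin
Product: 10 3-methoxy-4-(triisopropylsilyloxy)benzaldehyde
Conditions: TIPSCl, imidazole, DMF, rt
Reagents that add atoms: chlorotriisopropylsilane, CC(C)[Si](Cl)(C(C)C)C(C)C
Why: Imidazole-mediated silylation of the phenol; the triisopropylsilyl ether survives the borohydride and enolate steps and keeps the para oxygen of ring D electron-donating.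

Step 6
Reactants: 8 N-arylacetyl oxazolidinone; 10 silylated vanillin
Product: 12 (S)-3-[(2S,3S)-2-[5-allyl-2-(allyloxy)-3-methoxyphenyl]-3-hydroxy-3-(3-methoxy-4-triisopropylsilyloxyphenyl)propanoyl]-4-benzyloxazolidin-2-one, via Z-boron enolate 11 (not isolated)
Conditions: Bu2BOTf, iPr2NEt, CH2Cl2, −78 → 0 °C; then 10, −78 → 0 °C; pH 7 buffer, MeOH, H2O2, 0 °C
Reagents that add atoms: none
Why: Evans syn-aldol reaction: the Z-boron enolate reacts through a Zimmerman–Traxler chair on the face away from the benzyl group of the (S)-auxiliary, which sets the alpha carbon (the future C3, 2S here) and gives the syn carbinol (3S), the latter being without consequence since it is re-set in step 10.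

Step 7
Reactants: 12 aldol imide
Product: 13 (1S,2R)-2-[5-allyl-2-(allyloxy)-3-methoxyphenyl]-1-(3-methoxy-4-triisopropylsilyloxyphenyl)propane-1,3-diol
Conditions: LiBH4, MeOH (1 equiv), THF, 0 °C
Reagents that add atoms: none
Why: Reductive cleavage of the N-acyl oxazolidinone by LiBH4 delivers the primary alcohol without touching either stereocentre and releases the auxiliary for recovery.

Step 8
Reactants: 13 diol
Product: 14 (1S,2R)-2-[5-allyl-2-(allyloxy)-3-methoxyphenyl]-3-(tert-butyldiphenylsilyloxy)-1-(3-methoxy-4-triisopropylsilyloxyphenyl)propan-1-ol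
Conditions: TBDPSCl, imidazole, CH2Cl2, 0 °C
Reagents that add atoms: tert-butylchlorodiphenylsilane, CC(C)(C)[Si](Cl)(c1ccccc1)c1ccccc1
Why: Sterically controlled silylation of the primary hydroxyl in preference to the hindered benzylic one; capping the hydroxymethyl group before the cation step removes the retro-Prins loss of formaldehyde and a second oxygen nucleophile, and the product of step 10 emerges already protected.

Step 9
Reactants: 14 allyl aryl ether
Product: 15 (1S,2R)-2-(5-allyl-2-hydroxy-3-methoxyphenyl)-3-(tert-butyldiphenylsilyloxy)-1-(3-methoxy-4-triisopropylsilyloxyphenyl)propan-1-ol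
Conditions: Pd(PPh3)4 (3 mol %), morpholine, THF, rt
Reagents that add atoms: none
Why: Tsuji–Trost deallylation: zerovalent palladium ionises only the aryl allyl ether to a pi-allyl complex that morpholine intercepts, so the C-allyl group, the silyl ethers and the carbinol are untouched.

Step 10
Reactants: 15 syn phenol carbinol
Product: 16 (2S,3R)-5-allyl-3-[(tert-butyldiphenylsilyloxy)methyl]-7-methoxy-2-(3-methoxy-4-triisopropylsilyloxyphenyl)-2,3-dihydrobenzofuran
Conditions: BF3·OEt2 (0.3 equiv), CH2Cl2 (0.01 M), −40 → 0 °C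
Reagents that add atoms: none
Why: BF3·OEt2 ionises the C1 carbinol of 15 to a benzylic cation that the para silyloxy oxygen of ring D delocalises as a quinone-methide-type oxocarbenium ion, and the ring C phenol oxygen then adds to the cationic carbon. The closest known reaction type is the acid-mediated dehydrative cyclisation of 1-aryl-2-(2-hydroxyaryl)propan-1-ols to 2-aryl-2,3-dihydrobenzofurans. The single ring is closed in the 5-exo-trig mode, the oxygen attacking an sp2 carbon whose formal double bond to ring D lies outside the new ring. The new stereocentre C2 is controlled by the existing C3 centre: the phenol approaches the planar cation anti to the CH2OTBDPS group, and because the product can re-ionise the trans isomer is also the thermodynamic one, so the C1 configuration of 15 is irrelevant. The step needs O-cyclisation to outrun proton loss, formaldehyde extrusion and intermolecular arylation, which the silylated hydroxymethyl group, the short tether and high dilution should secure.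

Step 11
Reactants: 16 5-allyl dihydrobenzofuran; 17 (R)-but-3-en-2-ol
Product: 18 (2R,3E)-5-[(2S,3R)-3-[(tert-butyldiphenylsilyloxy)methyl]-7-methoxy-2-(3-methoxy-4-triisopropylsilyloxyphenyl)-2,3-dihydrobenzofuran-5-yl]pent-3-en-2-ol
Conditions: 17 (5 equiv), second-generation Hoveyda–Grubbs catalyst RuCl2(H2IMes)(=CH-C6H4-2-OiPr) (5 mol %), 1,4-benzoquinone (10 mol %), CH2Cl2, 40 °C
Reagents that add atoms: none
Why: Olefin cross-metathesis between the terminal allylarene and an excess of the secondary allylic alcohol should give the E-disubstituted alkene under thermodynamic control, the carbinol stereocentre taking no part; benzoquinone suppresses ruthenium hydride double-bond migration.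

Step 12
Reactants: 19 methyl (R)-2,3-dihydroxypropanoate
Product: 20 methyl (R)-3-(tert-butyldimethylsilyloxy)-2-hydroxypropanoate
Conditions: TBSCl, imidazole, CH2Cl2, 0 °C
Reagents that add atoms: tert-butylchlorodimethylsilane, CC(C)(C)[Si](C)(C)Cl
Why: Selective silylation of the primary hydroxyl of the diol ester, leaving the alpha hydroxyl free for the ether-forming step.

Step 13
Reactants: 20 alpha-hydroxy ester; 21 eugenol
Product: 22 methyl (S)-2-(4-allyl-2-methoxyphenoxy)-3-(tert-butyldimethylsilyloxy)propanoate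
Conditions: PPh3, DIAD, THF, 0 °C → rt
Reagents that add atoms: none
Why: Mitsunobu etherification of the alpha-hydroxy ester by the phenol proceeds by SN2 displacement of the oxyphosphonium group with inversion, turning the (R)-carbinol into the (S)-aryloxy centre.

Step 14
Reactants: 22 aryloxy ester
Product: 23 (S)-2-(4-allyl-2-methoxyphenoxy)-3-(tert-butyldimethylsilyloxy)-N-methoxy-N-methylpropanamide
Conditions: MeNH(OMe)·HCl, AlMe3, CH2Cl2, 0 °C → rt
Reagents that add atoms: N,O-dimethylhydroxylamine hydrochloride, CNOC.Cl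
Why: Aluminium amide aminolysis of the ester (Weinreb amide formation) under Lewis acidic, non-basic conditions that should not epimerise the alpha-aryloxy centre.

Step 15
Reactants: 24 4-bromo-2-methoxyphenol
Product: 25 (4-bromo-2-methoxyphenoxy)triisopropylsilane
Conditions: TIPSCl, imidazole, DMF, rt
Reagents that add atoms: chlorotriisopropylsilane, CC(C)[Si](Cl)(C(C)C)C(C)C
Why: Imidazole-mediated silylation of the phenol gives an aryl silyl ether that tolerates the organolithium step and falls off with the other silyl groups at the end.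

Step 16
Reactants: 25 aryl bromide; 23 Weinreb amide
Product: 27 (S)-2-(4-allyl-2-methoxyphenoxy)-3-(tert-butyldimethylsilyloxy)-1-(3-methoxy-4-triisopropylsilyloxyphenyl)propan-1-one, via aryllithium 26 (not isolated)
Conditions: n-BuLi, THF, −78 °C; then 23, −78 °C; aq. NH4Cl
Reagents that add atoms: none
Why: Bromine–lithium exchange followed by Weinreb ketone synthesis; the chelated tetrahedral adduct prevents double addition and keeps the alpha-aryloxy centre from enolising until the cold quench.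

Step 17
Reactants: 27 alpha-aryloxy ketone
Product: 28 (1R,2S)-2-(4-allyl-2-methoxyphenoxy)-3-(tert-butyldimethylsilyloxy)-1-(3-methoxy-4-triisopropylsilyloxyphenyl)propan-1-ol
Conditions: (R)-2-methyl-CBS-oxazaborolidine (0.5 equiv), catecholborane, toluene, −78 → −40 °C
Reagents that add atoms: none
Why: Corey–Bakshi–Shibata reduction in which the aryl group acts as the large substituent, so the (R)-oxazaborolidine delivers hydride to the face giving the 1R carbinol (erythro to the existing 2S centre) under reagent control; catecholborane is used because it leaves the allyl group alone at this temperature.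

Step 18
Reactants: 28 erythro alcohol
Product: 29 4-allyl-1-{[(1R,2S)-1,3-bis(tert-butyldimethylsilyloxy)-1-(3-methoxy-4-triisopropylsilyloxyphenyl)propan-2-yl]oxy}-2-methoxybenzene
Conditions: TBSOTf, 2,6-lutidine, CH2Cl2, −78 → 0 °C
Reagents that add atoms: tert-butyldimethylsilyl trifluoromethanesulfonate, CC(C)(C)[Si](C)(C)OS(=O)(=O)C(F)(F)F
Why: Silyl triflate silylation of the hindered benzylic alcohol under buffered, cold conditions; no stereocentre is affected.

Step 19
Reactants: 29 allylarene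
Product: 31 3-[4-{[(1R,2S)-1,3-bis(tert-butyldimethylsilyloxy)-1-(3-methoxy-4-triisopropylsilyloxyphenyl)propan-2-yl]oxy}-3-methoxyphenyl]propan-1-ol, via B-alkyl-9-BBN 30 (not isolated)
Conditions: 9-BBN, THF, 0 °C → rt; then NaOH, H2O2, 0 °C
Reagents that add atoms: hydrogen peroxide, OO
Why: Anti-Markovnikov hydroboration of the terminal alkene with 9-BBN and oxidative work-up give the primary alcohol.

Step 20
Reactants: 31 primary alcohol
Product: 33 3-[4-{[(1R,2S)-1,3-bis(tert-butyldimethylsilyloxy)-1-(3-methoxy-4-triisopropylsilyloxyphenyl)propan-2-yl]oxy}-3-methoxyphenyl]propanoic acid, via aldehyde 32 (not isolated)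
Conditions: TEMPO (20 mol %), PhI(OAc)2, MeCN/H2O (1:1), rt
Reagents that add atoms: water, O
Why: Oxoammonium (TEMPO) oxidation with PhI(OAc)2 in aqueous acetonitrile takes the primary alcohol through the aldehyde hydrate to the acid under conditions mild enough for silyl ethers and electron-rich arenes.

Step 21
Reactants: 18 allylic alcohol; 33 ring B acid
Product: 34 (2R,3E)-5-[(2S,3R)-3-[(tert-butyldiphenylsilyloxy)methyl]-7-methoxy-2-(3-methoxy-4-triisopropylsilyloxyphenyl)-2,3-dihydrobenzofuran-5-yl]pent-3-en-2-yl ester of acid 33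
Conditions: DCC, DMAP (10 mol %), CH2Cl2, 0 °C → rt
Reagents that add atoms: none
Why: Steglich esterification acylates the allylic alcohol at oxygen, so the carbinol configuration is retained.

Step 22
Reactants: 34 allylic ester
Product: 37 (2R,3S,4E)-2-(ring B benzyl)-3-(ring C methyl)hex-4-enoic acid with all silyl groups in place, via Z-silyl ketene acetal 35 (not isolated), via trimethylsilyl ester 36 (not isolated)
Conditions: LiN(iPr)2, THF/DMPU (4:1), −78 °C; Me3SiCl, −78 → 50 °C; then 0.5 M HCl, 0 °C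
Reagents that add atoms: none
Why: Ireland–Claisen rearrangement: the Z-silyl ketene acetal formed in the presence of DMPU rearranges through a chair with the methyl group equatorial, so chirality passes from the (R)-carbinol to C3 (S) and the equatorial benzyl group on the ketene acetal sets C2 (R) syn to it, the relationship that becomes the trans lactone.

Step 23
Reactants: 37 hexenoic acid
Product: 40 (3R,4R)-3-(ring B benzyl)-4-(ring C methyl)dihydrofuran-2(3H)-one with all five silyl groups in place, via ozonide 38 (not isolated), via hydroxy acid 39 (not isolated)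
Conditions: O3, CH2Cl2, −78 °C; then MeOH, NaBH4, −78 → 0 °C; then aq. citric acid (pH 4), rt
Reagents that add atoms: ozone, [O-][O+]=O
Why: Ozonolysis of the only C=C bond (which reacts far faster than the arenes) with borohydride work-up gives the gamma-hydroxy acid, which lactonises on mild acidification; neither stereocentre is touched.

Step 24
Reactants: 40 silylated lactone
Product: 41 CNP0298853.1
Conditions: TBAF, AcOH (1:1, 10 equiv), THF, 0 °C → rt
Reagents that add atoms: none
Why: Fluoride-mediated cleavage of all five silyl ethers in one operation, buffered with acetic acid so that the lactone, the phenylcoumaran and the aryl glycerol ether are not exposed to strong base.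

Compound list

1 | 5-allyl-2-hydroxy-3-methoxybenzaldehyde | O=Cc1cc(CC=C)cc(OC)c1O | starting material
2 | 5-allyl-2-(allyloxy)-3-methoxybenzaldehyde | O=Cc1cc(CC=C)cc(OC)c1OCC=C | intermediate
3 | 1-(allyloxy)-2-methoxy-6-(2-methoxyethenyl)-4-allylbenzene (E/Z mixture) | COC=Cc1cc(CC=C)cc(OC)c1OCC=C | intermediate
4 | 2-[5-allyl-2-(allyloxy)-3-methoxyphenyl]acetaldehyde | O=CCc1cc(CC=C)cc(OC)c1OCC=C | intermediate
5 | 2-[5-allyl-2-(allyloxy)-3-methoxyphenyl]acetic acid | OC(=O)Cc1cc(CC=C)cc(OC)c1OCC=C | intermediate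
6 | (S)-4-benzyl-2-oxazolidinone | O=C1OC[C@H](Cc2ccccc2)N1 | starting material
7 | mixed anhydride of 5 and pivalic acid | CC(C)(C)C(=O)OC(=O)Cc1cc(CC=C)cc(OC)c1OCC=C | intermediate
8 | (S)-3-{2-[5-allyl-2-(allyloxy)-3-methoxyphenyl]acetyl}-4-benzyloxazolidin-2-one | O=C1OC[C@H](Cc2ccccc2)N1C(=O)Cc1cc(CC=C)cc(OC)c1OCC=C | intermediate
9 | vanillin | COc1cc(C=O)ccc1O | starting material
10 | 3-methoxy-4-(triisopropylsilyloxy)benzaldehyde | COc1cc(C=O)ccc1O[Si](C(C)C)(C(C)C)C(C)C | intermediate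
11 | Z-dibutylboron enolate of 8 | O=C1OC[C@H](Cc2ccccc2)N1/C(OB(CCCC)CCCC)=C/c1cc(CC=C)cc(OC)c1OCC=C | intermediate
12 | (S)-3-[(2S,3S)-2-[5-allyl-2-(allyloxy)-3-methoxyphenyl]-3-hydroxy-3-(3-methoxy-4-triisopropylsilyloxyphenyl)propanoyl]-4-benzyloxazolidin-2-one | O=C1OC[C@H](Cc2ccccc2)N1C(=O)[C@@H](c1cc(CC=C)cc(OC)c1OCC=C)[C@H](O)c1ccc(O[Si](C(C)C)(C(C)C)C(C)C)c(OC)c1 | intermediate
13 | (1S,2R)-2-[5-allyl-2-(allyloxy)-3-methoxyphenyl]-1-(3-methoxy-4-triisopropylsilyloxyphenyl)propane-1,3-diol | C=CCOc1c(OC)cc(CC=C)cc1[C@H](CO)[C@H](O)c1ccc(O[Si](C(C)C)(C(C)C)C(C)C)c(OC)c1 | intermediate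
14 | (1S,2R)-2-[5-allyl-2-(allyloxy)-3-methoxyphenyl]-3-(tert-butyldiphenylsilyloxy)-1-(3-methoxy-4-triisopropylsilyloxyphenyl)propan-1-ol | C=CCOc1c(OC)cc(CC=C)cc1[C@H](CO[Si](c2ccccc2)(c2ccccc2)C(C)(C)C)[C@H](O)c2ccc(O[Si](C(C)C)(C(C)C)C(C)C)c(OC)c2 | intermediate
15 | (1S,2R)-2-(5-allyl-2-hydroxy-3-methoxyphenyl)-3-(tert-butyldiphenylsilyloxy)-1-(3-methoxy-4-triisopropylsilyloxyphenyl)propan-1-ol (syn; key-step precursor) | C=CCc1cc(OC)c(O)c(c1)[C@H](CO[Si](c2ccccc2)(c2ccccc2)C(C)(C)C)[C@H](O)c2ccc(O[Si](C(C)C)(C(C)C)C(C)C)c(OC)c2 | intermediate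
16 | (2S,3R)-5-allyl-3-[(tert-butyldiphenylsilyloxy)methyl]-7-methoxy-2-(3-methoxy-4-triisopropylsilyloxyphenyl)-2,3-dihydrobenzofuran (trans; key-step product) | C=CCc1cc(OC)c2c(c1)[C@H](CO[Si](c3ccccc3)(c3ccccc3)C(C)(C)C)[C@@H](c3ccc(O[Si](C(C)C)(C(C)C)C(C)C)c(OC)c3)O2 | intermediate
17 | (R)-but-3-en-2-ol | C[C@@H](O)C=C | starting material
18 | (2R,3E)-5-[(2S,3R)-3-[(tert-butyldiphenylsilyloxy)methyl]-7-methoxy-2-(3-methoxy-4-triisopropylsilyloxyphenyl)-2,3-dihydrobenzofuran-5-yl]pent-3-en-2-ol | C[C@@H](O)/C=C/Cc1cc(OC)c2c(c1)[C@H](CO[Si](c3ccccc3)(c3ccccc3)C(C)(C)C)[C@@H](c3ccc(O[Si](C(C)C)(C(C)C)C(C)C)c(OC)c3)O2 | intermediate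
19 | methyl (R)-2,3-dihydroxypropanoate | COC(=O)[C@H](O)CO | starting material
20 | methyl (R)-3-(tert-butyldimethylsilyloxy)-2-hydroxypropanoate | COC(=O)[C@H](O)CO[Si](C)(C)C(C)(C)C | intermediate
21 | eugenol (4-allyl-2-methoxyphenol) | C=CCc1ccc(O)c(OC)c1 | starting material
22 | methyl (S)-2-(4-allyl-2-methoxyphenoxy)-3-(tert-butyldimethylsilyloxy)propanoate | COC(=O)[C@@H](Oc1ccc(CC=C)cc1OC)CO[Si](C)(C)C(C)(C)C | intermediate
23 | (S)-2-(4-allyl-2-methoxyphenoxy)-3-(tert-butyldimethylsilyloxy)-N-methoxy-N-methylpropanamide | CON(C)C(=O)[C@@H](Oc1ccc(CC=C)cc1OC)CO[Si](C)(C)C(C)(C)C | intermediate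
24 | 4-bromo-2-methoxyphenol | COc1cc(Br)ccc1O | starting material
25 | (4-bromo-2-methoxyphenoxy)triisopropylsilane | COc1cc(Br)ccc1O[Si](C(C)C)(C(C)C)C(C)C | intermediate
26 | [3-methoxy-4-(triisopropylsilyloxy)phenyl]lithium | [Li]c1ccc(O[Si](C(C)C)(C(C)C)C(C)C)c(OC)c1 | intermediate
27 | (S)-2-(4-allyl-2-methoxyphenoxy)-3-(tert-butyldimethylsilyloxy)-1-(3-methoxy-4-triisopropylsilyloxyphenyl)propan-1-one | O=C(c1ccc(O[Si](C(C)C)(C(C)C)C(C)C)c(OC)c1)[C@@H](Oc1ccc(CC=C)cc1OC)CO[Si](C)(C)C(C)(C)C | intermediate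
28 | (1R,2S)-2-(4-allyl-2-methoxyphenoxy)-3-(tert-butyldimethylsilyloxy)-1-(3-methoxy-4-triisopropylsilyloxyphenyl)propan-1-ol (erythro) | COc1cc([C@@H](O)[C@H](CO[Si](C)(C)C(C)(C)C)Oc2ccc(CC=C)cc2OC)ccc1O[Si](C(C)C)(C(C)C)C(C)C | intermediate
29 | 4-allyl-1-{[(1R,2S)-1,3-bis(tert-butyldimethylsilyloxy)-1-(3-methoxy-4-triisopropylsilyloxyphenyl)propan-2-yl]oxy}-2-methoxybenzene | COc1cc([C@@H](O[Si](C)(C)C(C)(C)C)[C@H](CO[Si](C)(C)C(C)(C)C)Oc2ccc(CC=C)cc2OC)ccc1O[Si](C(C)C)(C(C)C)C(C)C | intermediate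
30 | B-[3-(ring B aryl)propyl]-9-borabicyclo[3.3.1]nonane derived from 29 | COc1cc([C@@H](O[Si](C)(C)C(C)(C)C)[C@H](CO[Si](C)(C)C(C)(C)C)Oc2ccc(CCCB3C4CCCC3CCC4)cc2OC)ccc1O[Si](C(C)C)(C(C)C)C(C)C | intermediate
31 | 3-[4-{[(1R,2S)-1,3-bis(tert-butyldimethylsilyloxy)-1-(3-methoxy-4-triisopropylsilyloxyphenyl)propan-2-yl]oxy}-3-methoxyphenyl]propan-1-ol | COc1cc([C@@H](O[Si](C)(C)C(C)(C)C)[C@H](CO[Si](C)(C)C(C)(C)C)Oc2ccc(CCCO)cc2OC)ccc1O[Si](C(C)C)(C(C)C)C(C)C | intermediate
32 | 3-[4-{[(1R,2S)-1,3-bis(tert-butyldimethylsilyloxy)-1-(3-methoxy-4-triisopropylsilyloxyphenyl)propan-2-yl]oxy}-3-methoxyphenyl]propanal | COc1cc([C@@H](O[Si](C)(C)C(C)(C)C)[C@H](CO[Si](C)(C)C(C)(C)C)Oc2ccc(CCC=O)cc2OC)ccc1O[Si](C(C)C)(C(C)C)C(C)C | intermediate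
33 | 3-[4-{[(1R,2S)-1,3-bis(tert-butyldimethylsilyloxy)-1-(3-methoxy-4-triisopropylsilyloxyphenyl)propan-2-yl]oxy}-3-methoxyphenyl]propanoic acid | COc1cc([C@@H](O[Si](C)(C)C(C)(C)C)[C@H](CO[Si](C)(C)C(C)(C)C)Oc2ccc(CCC(O)=O)cc2OC)ccc1O[Si](C(C)C)(C(C)C)C(C)C | intermediate
34 | ester of acid 33 with alcohol 18, (R)-configured at the allylic carbinol, E alkene | COc1cc([C@@H](O[Si](C)(C)C(C)(C)C)[C@H](CO[Si](C)(C)C(C)(C)C)Oc2ccc(CCC(=O)O[C@H](C)/C=C/Cc3cc(OC)c4c(c3)[C@H](CO[Si](c5ccccc5)(c5ccccc5)C(C)(C)C)[C@@H](c3ccc(O[Si](C(C)C)(C(C)C)C(C)C)c(OC)c3)O4)cc2OC)ccc1O[Si](C(C)C)(C(C)C)C(C)C | intermediate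
35 | Z-trimethylsilyl ketene acetal of 34 (benzyl group cis to OSiMe3) | COc1cc([C@@H](O[Si](C)(C)C(C)(C)C)[C@H](CO[Si](C)(C)C(C)(C)C)Oc2ccc(C/C=C(\O[Si](C)(C)C)O[C@H](C)/C=C/Cc3cc(OC)c4c(c3)[C@H](CO[Si](c5ccccc5)(c5ccccc5)C(C)(C)C)[C@@H](c3ccc(O[Si](C(C)C)(C(C)C)C(C)C)c(OC)c3)O4)cc2OC)ccc1O[Si](C(C)C)(C(C)C)C(C)C | intermediate
36 | trimethylsilyl ester of acid 37 | COc1cc([C@@H](O[Si](C)(C)C(C)(C)C)[C@H](CO[Si](C)(C)C(C)(C)C)Oc2ccc(C[C@@H](C(=O)O[Si](C)(C)C)[C@H](/C=C/C)Cc3cc(OC)c4c(c3)[C@H](CO[Si](c5ccccc5)(c5ccccc5)C(C)(C)C)[C@@H](c3ccc(O[Si](C(C)C)(C(C)C)C(C)C)c(OC)c3)O4)cc2OC)ccc1O[Si](C(C)C)(C(C)C)C(C)C | intermediate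
37 | (2R,3S,4E)-2-(ring B benzyl)-3-(ring C methyl)hex-4-enoic acid, silyl groups as in 34 | COc1cc([C@@H](O[Si](C)(C)C(C)(C)C)[C@H](CO[Si](C)(C)C(C)(C)C)Oc2ccc(C[C@@H](C(O)=O)[C@H](/C=C/C)Cc3cc(OC)c4c(c3)[C@H](CO[Si](c5ccccc5)(c5ccccc5)C(C)(C)C)[C@@H](c3ccc(O[Si](C(C)C)(C(C)C)C(C)C)c(OC)c3)O4)cc2OC)ccc1O[Si](C(C)C)(C(C)C)C(C)C | intermediate
38 | secondary ozonide (1,2,4-trioxolane, isomer mixture at the ring carbons) of 37 | COc1cc([C@@H](O[Si](C)(C)C(C)(C)C)[C@H](CO[Si](C)(C)C(C)(C)C)Oc2ccc(C[C@@H](C(O)=O)[C@H](C6OOC(C)O6)Cc3cc(OC)c4c(c3)[C@H](CO[Si](c5ccccc5)(c5ccccc5)C(C)(C)C)[C@@H](c3ccc(O[Si](C(C)C)(C(C)C)C(C)C)c(OC)c3)O4)cc2OC)ccc1O[Si](C(C)C)(C(C)C)C(C)C | intermediate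
39 | (2R,3R)-2-(ring B benzyl)-3-(ring C methyl)-4-hydroxybutanoic acid, silyl groups as in 34 | COc1cc([C@@H](O[Si](C)(C)C(C)(C)C)[C@H](CO[Si](C)(C)C(C)(C)C)Oc2ccc(C[C@@H](C(O)=O)[C@H](CO)Cc3cc(OC)c4c(c3)[C@H](CO[Si](c5ccccc5)(c5ccccc5)C(C)(C)C)[C@@H](c3ccc(O[Si](C(C)C)(C(C)C)C(C)C)c(OC)c3)O4)cc2OC)ccc1O[Si](C(C)C)(C(C)C)C(C)C | intermediate
40 | (3R,4R)-trans-3,4-disubstituted dihydrofuran-2(3H)-one: the target carrying two aryl triisopropylsilyl ethers, two tert-butyldimethylsilyl ethers on the glycerol unit and the tert-butyldiphenylsilyl ether on the benzofuran hydroxymethyl group | COc1cc([C@@H](O[Si](C)(C)C(C)(C)C)[C@H](CO[Si](C)(C)C(C)(C)C)Oc2ccc(C[C@H]3C(=O)OC[C@@H]3Cc3cc(OC)c4c(c3)[C@H](CO[Si](c5ccccc5)(c5ccccc5)C(C)(C)C)[C@@H](c3ccc(O[Si](C(C)C)(C(C)C)C(C)C)c(OC)c3)O4)cc2OC)ccc1O[Si](C(C)C)(C(C)C)C(C)C | intermediate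
41 | CNP0298853.1 | COc1cc([C@@H](O)[C@H](CO)Oc2ccc(C[C@H]3C(=O)OC[C@@H]3Cc3cc(OC)c4c(c3)[C@H](CO)[C@@H](c3ccc(O)c(OC)c3)O4)cc2OC)ccc1O | target

Total step count: 24.
Longest linear sequence: 14 steps (steps 1–4, 6–11 and 21–24, from aldehyde 1).

Steps most likely to fail

Step 10. The benzylic cation may be diverted before the ring closes, by proton loss to a stilbene-type alkene, by intermolecular capture on one of the electron-rich rings, or by acid-induced loss of a silyl group. The fallback replaces the cation by an anionic quinone methide. It sets out from 14, whose carbinol is acetylated (Ac2O, pyridine, DMAP) to the benzylic acetate F1. Deallylation as in step 9 gives the free ring C phenol acetate F2. CsF in DMF at 0 °C then cleaves only the aryl silyl ether, and the ring D phenoxide expels acetate to give the para-quinone methide F3. The ring C phenoxide adds to it in a reversible intramolecular 1,6-addition, which should settle on the trans-dihydrobenzofuran ring D phenol F4. Silylation with TIPSCl and imidazole comes back to the route at 16.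

Step 17. Facial selectivity at the ketone may be poor if the oxazaborolidine does not distinguish the aryl group clearly from the bulky alpha-aryloxy alkyl group, which would give an erythro/threo mixture. The fallback forms the carbinol by carbon–carbon bond formation instead of by reduction. It sets out from ester 22, which iBu2AlH in toluene at −78 °C reduces to (S)-2-(4-allyl-2-methoxyphenoxy)-3-(tert-butyldimethylsilyloxy)propanal F5, used cold. Addition of [3-methoxy-4-(triisopropylsilyloxy)phenyl]magnesium bromide F6 (from 25 and Mg in THF) should follow the polar Felkin–Anh model, with the aryloxy group anti to the incoming aryl, which leads to the erythro alcohol and comes back to the route at 28.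

Step 22. Leakage of enolate geometry may erode the C2 configuration, because any ketene acetal with the benzyl group cis to the allylic oxygen rearranges to the C2 epimer. The fallback replaces kinetic control by thermodynamic control at the lactone stage. It sets out from the unseparated acid 37, which then contains its (2S,3S)-epimer F7. Step 23 run on this mixture turns F7 into the cis-(3S,4R)-lactone F8 alongside 40. DBU in toluene (rt → 60 °C) epimerises the alpha carbon of F8, and the more stable trans-3,4-dibenzyl lactone should result, which comes back to the route at 40.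

Further compounds

F1 | step 10 | (1S,2R)-2-[5-allyl-2-(allyloxy)-3-methoxyphenyl]-3-(tert-butyldiphenylsilyloxy)-1-(3-methoxy-4-triisopropylsilyloxyphenyl)propyl acetate | C=CCOc1c(OC)cc(CC=C)cc1[C@H](CO[Si](c2ccccc2)(c2ccccc2)C(C)(C)C)[C@H](OC(C)=O)c2ccc(O[Si](C(C)C)(C(C)C)C(C)C)c(OC)c2
F2 | step 10 | (1S,2R)-2-(5-allyl-2-hydroxy-3-methoxyphenyl)-3-(tert-butyldiphenylsilyloxy)-1-(3-methoxy-4-triisopropylsilyloxyphenyl)propyl acetate | C=CCc1cc(OC)c(O)c(c1)[C@H](CO[Si](c2ccccc2)(c2ccccc2)C(C)(C)C)[C@H](OC(C)=O)c2ccc(O[Si](C(C)C)(C(C)C)C(C)C)c(OC)c2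
F3 | step 10 | 4-[(R)-2-(5-allyl-2-hydroxy-3-methoxyphenyl)-3-(tert-butyldiphenylsilyloxy)propylidene]-2-methoxycyclohexa-2,5-dien-1-one (para-quinone methide, formed in the flask) | C=CCc1cc(OC)c(O)c(c1)[C@H](CO[Si](c2ccccc2)(c2ccccc2)C(C)(C)C)C=C1C=CC(=O)C(OC)=C1
F4 | step 10 | 4-[(2S,3R)-5-allyl-3-[(tert-butyldiphenylsilyloxy)methyl]-7-methoxy-2,3-dihydrobenzofuran-2-yl]-2-methoxyphenol | C=CCc1cc(OC)c2c(c1)[C@H](CO[Si](c3ccccc3)(c3ccccc3)C(C)(C)C)[C@@H](c3ccc(O)c(OC)c3)O2
F5 | step 17 | (S)-2-(4-allyl-2-methoxyphenoxy)-3-(tert-butyldimethylsilyloxy)propanal | O=C[C@@H](Oc1ccc(CC=C)cc1OC)CO[Si](C)(C)C(C)(C)C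
F6 | step 17 | [3-methoxy-4-(triisopropylsilyloxy)phenyl]magnesium bromide | COc1cc([Mg]Br)ccc1O[Si](C(C)C)(C(C)C)C(C)C
F7 | step 22 | (2S,3S,4E)-epimer of acid 37 | COc1cc([C@@H](O[Si](C)(C)C(C)(C)C)[C@H](CO[Si](C)(C)C(C)(C)C)Oc2ccc(C[C@H](C(O)=O)[C@H](/C=C/C)Cc3cc(OC)c4c(c3)[C@H](CO[Si](c5ccccc5)(c5ccccc5)C(C)(C)C)[C@@H](c3ccc(O[Si](C(C)C)(C(C)C)C(C)C)c(OC)c3)O4)cc2OC)ccc1O[Si](C(C)C)(C(C)C)C(C)C
F8 | step 22 | cis-(3S,4R)-epimer of lactone 40 | COc1cc([C@@H](O[Si](C)(C)C(C)(C)C)[C@H](CO[Si](C)(C)C(C)(C)C)Oc2ccc(C[C@@H]3C(=O)OC[C@@H]3Cc3cc(OC)c4c(c3)[C@H](CO[Si](c5ccccc5)(c5ccccc5)C(C)(C)C)[C@@H](c3ccc(O[Si](C(C)C)(C(C)C)C(C)C)c(OC)c3)O4)cc2OC)ccc1O[Si](C(C)C)(C(C)C)C(C)C
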